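**Retrosynthetic overview**

1. Feature: in isochromene numbering (ring A = pyran O2, C1, C3, C4, C4a, C8a; ring B = carbocycle C4a, C5, C6, C7, C8, C8a) the segment C6(=O)–C7(CH3)(O-aroyl)–C8(=O) is a 2-acyloxy-2-methylmalonyl unit flanked by two nucleophilic carbons, C5 and C8a. The single stereocentre C7 is therefore fixed only by which malonyl carbonyl is joined to C5 and which to C8a.
2. Last disconnections: aryl O–Si cleavage, and before it ring A through the O2–C3 bond (6-endo-dig addition of the C1 enol oxygen to a pentenynyl group on C4a).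
3. Key disconnection: C5–C6 and C8–C8a of ring B, a formal [3+3] double C-acylation of the TBS dienol ether of (E)-3-methylocta-2,6-dien-4-ynal by an enantiopure malonyl unit whose chloride arm becomes C6 and whose methyl ester arm becomes C8.
4. Malonyl unit: dimethyl methylmalonate is brominated and the bromide is displaced by the caesium salt of silyl-protected 4-hydroxy-2-methoxy-6-methylbenzoic acid, so the C7–O bond is made by O-alkylation. The diester is then desymmetrised with pig liver esterase and converted to the acid chloride. The dienol silane comes from crotonaldehyde (Corey–Fuchs) and 4-methoxybut-3-en-2-one.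
5. Ring order: ring B (step 11), then ring A (step 12).

Key step: step 11

Abbreviation: ArCO = 2-methoxy-6-methyl-4-[(triisopropylsilyl)oxy]benzoyl; locants C1–C8a are those of the isochromene core of the target.

Assumption: pig liver esterase is taken to hydrolyse the pro-S methoxycarbonyl group of the prochiral aroyloxymalonate and so to give the (R)-half acid; the sense and level of this selectivity are substrate-dependent and would have to be confirmed.

**Route**

Step 1
Reactants: 1 2,4-dihydroxy-6-methylbenzaldehyde
Product: 2 2-hydroxy-6-methyl-4-[(triisopropylsilyl)oxy]benzaldehyde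
Conditions: TIPSCl (1.05 equiv), imidazole, CH2Cl2, 0 °C
Reagents that add atoms: triisopropylsilyl chloride, CC(C)[Si](Cl)(C(C)C)C(C)C
Why: Silyl ether formation should be selective for the 4-OH because the 2-OH is held in a hydrogen bond to the formyl group, and TIPS is chosen because this aryl ether must later survive a caesium carboxylate in DMF, the esterase buffer, ZnBr2 and DBU.

Step 2
Reactants: 2 2-hydroxy-6-methyl-4-[(triisopropylsilyl)oxy]benzaldehyde
Product: 3 2-methoxy-6-methyl-4-[(triisopropylsilyl)oxy]benzaldehyde
Conditions: MeOH, PPh3, DIAD, THF, 0 °C → rt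
Reagents that add atoms: methanol, CO
Why: A Mitsunobu etherification methylates the chelated phenol under neutral conditions, so the aryl silyl ether para to the formyl group is not cleaved as it could be with MeI and carbonate.

Step 3
Reactants: 3 2-methoxy-6-methyl-4-[(triisopropylsilyl)oxy]benzaldehyde
Product: 4 2-methoxy-6-methyl-4-[(triisopropylsilyl)oxy]benzoic acid
Conditions: NaClO2, NaH2PO4, 2-methyl-2-butene, t-BuOH/H2O, 0 °C → rt
Reagents that add atoms: sodium chlorite, [Na+].[O-]Cl=O
Why: The Pinnick oxidation converts hindered, electron-rich benzaldehydes into acids at pH 3–4 with the hypochlorite by-product trapped by the alkene, and it avoids the forcing saponification of a di-ortho-substituted methyl benzoate that a silyl ether would not outlast.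

Step 4
Reactants: 5 dimethyl methylmalonate
Product: 6 dimethyl 2-bromo-2-methylmalonate
Conditions: Br2 (1.05 equiv), 1,2-dichloroethane, 60 °C
Reagents that add atoms: bromine, BrBr
Why: Bromination through the enol replaces the single acidic C–H of the malonate, as in the classical preparation of bromomalonates, and cannot go further.

Step 5
Reactants: 6 dimethyl 2-bromo-2-methylmalonate; 4 2-methoxy-6-methyl-4-[(triisopropylsilyl)oxy]benzoic acid
Product: 8 dimethyl 2-methyl-2-(ArCO-oxy)malonate, via caesium aroate 7 (not isolated)
Conditions: Cs2CO3 (0.5 equiv), DMF, 4 Å MS, rt → 40 °C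
Reagents that add atoms: none
Why: O-Alkylation of a caesium carboxylate by an α-bromo carbonyl compound (SN2 at a carbon activated by two ester groups) makes the C7–O bond with the carboxylate oxygen as nucleophile, so the di-ortho-substituted aroyl carbon never has to be attacked by a tertiary alcohol.

Step 6
Reactants: 8 dimethyl 2-methyl-2-(ArCO-oxy)malonate
Product: 9 (2R)-3-methoxy-2-methyl-3-oxo-2-(ArCO-oxy)propanoic acid
Conditions: pig liver esterase, 0.1 M phosphate buffer pH 7.5/DMSO 9:1, rt; then citric acid to pH 3
Reagents that add atoms: water, O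
Why: Esterase hydrolysis of prochiral 2,2-disubstituted dimethyl malonates is an established desymmetrisation that stops at the half ester, the quaternary stereocentre being set by the enzyme's choice of the pro-S ester group (see assumption), while the hindered tertiary aroate and the silyl ether are not substrates at this pH.

Step 7
Reactants: 9 (2R)-3-methoxy-2-methyl-3-oxo-2-(ArCO-oxy)propanoic acid
Product: 10 methyl (2S)-3-chloro-2-methyl-3-oxo-2-(ArCO-oxy)propanoate
Conditions: (COCl)2, DMF (cat.), CH2Cl2, 0 °C → rt; evaporate and use crude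
Reagents that add atoms: oxalyl chloride, ClC(=O)C(=O)Cl
Why: Vilsmeier-type activation gives the acid chloride under mild conditions, and since the quaternary centre has no α-hydrogen neither ketene formation nor epimerisation is possible (the change of descriptor from R to S is a priority effect only).

Step 8
Reactants: 11 (E)-crotonaldehyde
Product: 12 (E)-1,1-dibromopenta-1,3-diene
Conditions: CBr4, PPh3, CH2Cl2, 0 °C
Reagents that add atoms: carbon tetrabromide, BrC(Br)(Br)Br
Why: The first stage of the Corey–Fuchs sequence (Ramirez dibromo-olefination) converts the enal into the 1,1-dibromodiene without touching the E double bond.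

Step 9
Reactants: 12 (E)-1,1-dibromopenta-1,3-diene; 13 (E)-4-methoxybut-3-en-2-one
Product: 16 (2E,6E)-3-methylocta-2,6-dien-4-ynal, via lithium (E)-pent-3-en-1-ynide 14 (not isolated), via methoxy dienynol 15 (not isolated)
Conditions: n-BuLi (2.0 equiv), THF, −78 → −20 °C; then 13, −78 °C; then 1 M HCl, THF, 0 °C → rt
Reagents that add atoms: water, O
Why: Bromine–lithium exchange and carbenoid rearrangement (second Corey–Fuchs stage) give the lithium acetylide, which adds 1,2 to the ketone of the vinylogous ester, and aqueous acid then ionises the tertiary carbinol with help from the enol ether and hydrolyses the oxocarbenium ion (alkylative 1,3-carbonyl transposition) to the β-methyl enal, either C2=C3 isomer of which serves in step 10.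

Step 10
Reactants: 16 (2E,6E)-3-methylocta-2,6-dien-4-ynal
Product: 17 tert-butyl(dimethyl){[(1E,6E)-3-methylideneocta-1,6-dien-4-yn-1-yl]oxy}silane
Conditions: TBSOTf, Et3N, Et2O, 0 °C → rt; non-aqueous work-up, use fresh
Reagents that add atoms: tert-butyldimethylsilyl triflate, CC(C)(C)[Si](C)(C)OS(=O)(=O)C(F)(F)F
Why: Soft enolisation (O-silylation of the aldehyde, then deprotonation by Et3N at the only γ-C–H, the 3-methyl group) is the standard preparation of aldehyde dienol silanes, and the geometry of the enol ether is of no consequence for step 11.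

Step 11
Reactants: 17 tert-butyl(dimethyl){[(1E,6E)-3-methylideneocta-1,6-dien-4-yn-1-yl]oxy}silane; 10 methyl (2S)-3-chloro-2-methyl-3-oxo-2-(ArCO-oxy)propanoate
Product: 19 ring B formyl enol (1S)-3-formyl-2-hydroxy-1-methyl-6-oxo-4-[(E)-pent-3-en-1-yn-1-yl]cyclohexa-2,4-dien-1-yl 2-methoxy-6-methyl-4-[(triisopropylsilyl)oxy]benzoate, via keto enal ester 18 (not isolated)
Conditions: 17 (1.3 equiv), ZnBr2 (20 mol%), CH2Cl2, −20 °C → rt; then DBU (3 equiv), 4 Å MS, 0 °C → rt; 1 M HCl work-up
Reagents that add atoms: none
Why: Proposed new method: ZnBr2 activates the acid chloride of 10, the terminal CH2 carbon of dienol silane 17 (the future C5) attacks it with loss of TBSCl to form C5–C6 and give keto enal 18, and DBU then deprotonates the C5 methylene, now flanked by the ketone and the enal, to a delocalised dienolate whose aldehyde α-carbon (C8a) adds to the methyl ester and expels methoxide, forming C8–C8a. The closest known reactions are the Lewis acid-mediated vinylogous Mukaiyama acylation of 1-silyloxy dienes, the Dieckmann condensation and [3+3] cyclisations of 1,3-dinucleophiles with malonyl dielectrophiles, which have not been combined in one flask on an aldehyde dienol silane and an unsymmetrical malonyl unit. Ring B is closed by a 6-exo-trig (enolexo) attack on the ester carbonyl, and the closure is pulled forward by formation of the stabilised enolate of the β-keto aldehyde 19, which also shields the 2,2-disubstituted 1,3-dione from retro-Claisen cleavage. No stereocentre is formed: C7 comes from 10 unchanged, having no α-hydrogen, and its R configuration in the target follows only from the chloride arm becoming C6 and the ester arm C8 (the S descriptor of 19 is a priority effect of the enol tautomer). The selectivity needed is therefore acylation by the chloride at C5 and never at C8a or at oxygen, which is secured by the γ-preference of aldehyde-derived dienol silanes under Lewis acid (largest HOMO coefficient and least hindrance at the terminal carbon) and by the inertness of the methyl ester until base is added. For the second bond there is no alternative, because from the dienolate only C8a can reach the ester through a six-membered transition state.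

Step 12
Reactants: 19 ring B formyl enol
Product: 20 (7R)-7-methyl-6,8-dioxo-3-[(E)-prop-1-en-1-yl]-7,8-dihydro-6H-isochromen-7-yl 2-methoxy-6-methyl-4-[(triisopropylsilyl)oxy]benzoate
Conditions: AgOTf (10 mol%), CH2Cl2, rt, dark
Reagents that add atoms: none
Why: AgOTf activates the alkyne as a π-acid and the C1 oxygen of the hydroxymethylene tautomer adds to C3 in a 6-endo-dig cycloisomerisation (as for o-alkynyl carbonyl compounds going to isochromenes), C3 being favoured over the 5-exo position C4 because it is the terminus of the ynenone and carries the cation-stabilising propenyl group, and protodemetalation at C4 completes ring A without touching C7.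

Step 13
Reactants: 20 silyl-protected isochromenedione
Product: 21 (7R)-7-methyl-6,8-dioxo-3-[(E)-prop-1-en-1-yl]-7,8-dihydro-6H-isochromen-7-yl 4-hydroxy-2-methoxy-6-methylbenzoate (target)
Conditions: TBAF, AcOH (1:1), THF, 0 °C
Reagents that add atoms: none
Why: Fluoride cleaves the aryl silyl ether rapidly, and buffering with acetic acid protects the electrophilic, base-sensitive isochromenedione core and the C7 ester.

**Compound list**

1 | 2,4-dihydroxy-6-methylbenzaldehyde | O=Cc1c(C)cc(O)cc1O | starting material
2 | 2-hydroxy-6-methyl-4-[(triisopropylsilyl)oxy]benzaldehyde | O=Cc1c(C)cc(O[Si](C(C)C)(C(C)C)C(C)C)cc1O | intermediate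
3 | 2-methoxy-6-methyl-4-[(triisopropylsilyl)oxy]benzaldehyde | O=Cc1c(C)cc(O[Si](C(C)C)(C(C)C)C(C)C)cc1OC | intermediate
4 | 2-methoxy-6-methyl-4-[(triisopropylsilyl)oxy]benzoic acid | OC(=O)c1c(C)cc(O[Si](C(C)C)(C(C)C)C(C)C)cc1OC | intermediate
5 | dimethyl methylmalonate | COC(=O)C(C)C(=O)OC | starting material
6 | dimethyl 2-bromo-2-methylmalonate | COC(=O)C(C)(Br)C(=O)OC | intermediate
7 | caesium 2-methoxy-6-methyl-4-[(triisopropylsilyl)oxy]benzoate | [Cs+].[O-]C(=O)c1c(C)cc(O[Si](C(C)C)(C(C)C)C(C)C)cc1OC | intermediate (not isolated)
8 | dimethyl 2-methyl-2-({2-methoxy-6-methyl-4-[(triisopropylsilyl)oxy]benzoyl}oxy)malonate | COC(=O)C(C)(OC(=O)c1c(C)cc(O[Si](C(C)C)(C(C)C)C(C)C)cc1OC)C(=O)OC | intermediate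
9 | (2R)-3-methoxy-2-methyl-3-oxo-2-({2-methoxy-6-methyl-4-[(triisopropylsilyl)oxy]benzoyl}oxy)propanoic acid | OC(=O)[C@@](C)(OC(=O)c1c(C)cc(O[Si](C(C)C)(C(C)C)C(C)C)cc1OC)C(=O)OC | intermediate
10 | methyl (2S)-3-chloro-2-methyl-3-oxo-2-({2-methoxy-6-methyl-4-[(triisopropylsilyl)oxy]benzoyl}oxy)propanoate | ClC(=O)[C@@](C)(OC(=O)c1c(C)cc(O[Si](C(C)C)(C(C)C)C(C)C)cc1OC)C(=O)OC | intermediate
11 | (E)-crotonaldehyde | C/C=C/C=O | starting material
12 | (E)-1,1-dibromopenta-1,3-diene | C/C=C/C=C(Br)Br | intermediate
13 | (E)-4-methoxybut-3-en-2-one | CO/C=C/C(C)=O | starting material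
14 | lithium (E)-pent-3-en-1-ynide | [Li]C#C/C=C/C | intermediate (not isolated)
15 | (1E,6E)-1-methoxy-3-methylocta-1,6-dien-4-yn-3-ol (racemic, first formed as its lithium alkoxide) | CO/C=C/C(C)(O)C#C/C=C/C | intermediate (not isolated)
16 | (2E,6E)-3-methylocta-2,6-dien-4-ynal (2E drawn; any 2Z isomer is carried along) | C/C=C/C#C/C(C)=C/C=O | intermediate
17 | tert-butyl(dimethyl){[(1E,6E)-3-methylideneocta-1,6-dien-4-yn-1-yl]oxy}silane | C/C=C/C#CC(=C)/C=C/O[Si](C)(C)C(C)(C)C | intermediate
18 | methyl (2R)-2-methyl-3,7-dioxo-5-[(E)-pent-3-en-1-yn-1-yl]-2-({2-methoxy-6-methyl-4-[(triisopropylsilyl)oxy]benzoyl}oxy)hept-5-enoate (mixture of C5=C6 isomers) | C/C=C/C#CC(=CC=O)CC(=O)[C@@](C)(OC(=O)c1c(C)cc(O[Si](C(C)C)(C(C)C)C(C)C)cc1OC)C(=O)OC | intermediate (not isolated)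
19 | (1S)-3-formyl-2-hydroxy-1-methyl-6-oxo-4-[(E)-pent-3-en-1-yn-1-yl]cyclohexa-2,4-dien-1-yl 2-methoxy-6-methyl-4-[(triisopropylsilyl)oxy]benzoate | C/C=C/C#CC1=CC(=O)[C@@](C)(OC(=O)c2c(C)cc(O[Si](C(C)C)(C(C)C)C(C)C)cc2OC)C(O)=C1C=O | intermediate
20 | (7R)-7-methyl-6,8-dioxo-3-[(E)-prop-1-en-1-yl]-7,8-dihydro-6H-isochromen-7-yl 2-methoxy-6-methyl-4-[(triisopropylsilyl)oxy]benzoate | C/C=C/C1=CC2=CC(=O)[C@@](C)(OC(=O)c3c(C)cc(O[Si](C(C)C)(C(C)C)C(C)C)cc3OC)C(=O)C2=CO1 | intermediate
21 | (7R)-7-methyl-6,8-dioxo-3-[(E)-prop-1-en-1-yl]-7,8-dihydro-6H-isochromen-7-yl 4-hydroxy-2-methoxy-6-methylbenzoate | C/C=C/C1=CC2=CC(=O)[C@@](C)(OC(=O)c3c(C)cc(O)cc3OC)C(=O)C2=CO1 | target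

**Step count**

Total steps: 13. Longest linear sequence: 9 steps (1, 2, 3, 5, 6, 7, 11, 12, 13).

**Steps most likely to fail**

Step 11 (key step, proposed new method). Several processes could defeat it:
- acylation of the dienol silane at the α-carbon or at oxygen instead of the terminal carbon;
- ionisation of the hindered α-acyloxy acid chloride with participation of the aroyl carbonyl group;
- Lewis acid-induced oligomerisation of the dienyne before the hindered chloride reacts;
- retro-Claisen cleavage of the β-keto ester by the liberated methoxide faster than ring closure.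

The fallback uses known reactions only and sets out from 10 and 17. Acid chloride 10 would be reduced with LiAlH(OtBu)3 (THF, −78 °C) to the aldehyde methyl (2R)-2-methyl-3-oxo-2-(ArCO-oxy)propanoate F1. A vinylogous Mukaiyama aldol addition of 17 to F1 (BF3·OEt2, CH2Cl2, −78 °C), a well-precedented γ-selective reaction of aldehyde dienol silanes, should give the δ-hydroxy enal methyl (2R)-3-hydroxy-2-methyl-7-oxo-5-[(E)-pent-3-en-1-yn-1-yl]-2-(ArCO-oxy)hept-5-enoate F2 as a mixture of carbinol epimers. Dess–Martin oxidation of F2 would then give keto enal ester 18, now isolated, and a separate Dieckmann closure with DBU rejoins the route at 19. The pairing of arms, and so the configuration at C7, is the same as in the main route.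

Step 6. The large, lipophilic diester may be turned over slowly, or the two enantiotopic ester groups may be discriminated poorly or in the opposite sense. The fallback sets out from 8. Monohydrolysis with Me3SnOH (1,2-dichloroethane, 70 °C), which spares the silyl ether, would give the racemic half acid 3-methoxy-2-methyl-3-oxo-2-(ArCO-oxy)propanoic acid F3. This would be resolved by preparative chromatography on a chiral stationary phase (or by crystallisation of its salts with a chiral amine). The (S)-half acid F4 is set aside and the (R)-enantiomer is 9, where the route is rejoined; the configuration would be assigned by crystallography of an amine salt.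

Step 5. The carboxylate may act as a base and eliminate HBr from the tertiary bromide to give dimethyl methylidenemalonate, which would then take up the carboxylate by conjugate addition, or bromine may be transferred to the electron-rich arene, instead of substitution. The fallback sets out from 4. Rh2(OAc)4-catalysed O–H insertion of commercial dimethyl diazomalonate into acid 4 (CH2Cl2, rt) would give dimethyl 2-(ArCO-oxy)malonate F5. C-Methylation of F5 (MeI, K2CO3, acetone) then returns to 8.

**Further compounds**

F1 | step 11 | methyl (2R)-2-methyl-3-oxo-2-({2-methoxy-6-methyl-4-[(triisopropylsilyl)oxy]benzoyl}oxy)propanoate | O=C[C@@](C)(OC(=O)c1c(C)cc(O[Si](C(C)C)(C(C)C)C(C)C)cc1OC)C(=O)OC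
F2 | step 11 | methyl (2R)-3-hydroxy-2-methyl-7-oxo-5-[(E)-pent-3-en-1-yn-1-yl]-2-({2-methoxy-6-methyl-4-[(triisopropylsilyl)oxy]benzoyl}oxy)hept-5-enoate (mixture at C3 and about C5=C6) | C/C=C/C#CC(=CC=O)CC(O)[C@@](C)(OC(=O)c1c(C)cc(O[Si](C(C)C)(C(C)C)C(C)C)cc1OC)C(=O)OC
F3 | step 6 | racemic 3-methoxy-2-methyl-3-oxo-2-({2-methoxy-6-methyl-4-[(triisopropylsilyl)oxy]benzoyl}oxy)propanoic acid | OC(=O)C(C)(OC(=O)c1c(C)cc(O[Si](C(C)C)(C(C)C)C(C)C)cc1OC)C(=O)OC
F4 | step 6 | (2S)-3-methoxy-2-methyl-3-oxo-2-({2-methoxy-6-methyl-4-[(triisopropylsilyl)oxy]benzoyl}oxy)propanoic acid | OC(=O)[C@](C)(OC(=O)c1c(C)cc(O[Si](C(C)C)(C(C)C)C(C)C)cc1OC)C(=O)OC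
F5 | step 5 | dimethyl 2-({2-methoxy-6-methyl-4-[(triisopropylsilyl)oxy]benzoyl}oxy)malonate | COC(=O)C(OC(=O)c1c(C)cc(O[Si](C(C)C)(C(C)C)C(C)C)cc1OC)C(=O)OC
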